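Start from the leftover in the larch run: 1.00 M of starting material against 0.800 M of reagent, the limiting reagent by charge, leaves 0.200 M of starting material without a partner. The ash run repeats that charge and runs longer.

common to all: free catalyst 0.0200 M

| run | starting material | reagent | time |
|---|---|---|---|
| larch | 1.00 M | 0.800 M |  |
| cedar | 3.00 M | 0.800 M |  |
| oak | 1.00 M | 2.40 M |  |
| ash | 1.00 M | 0.800 M | 48 min |

| run | time / min | [target] / M |
|---|---|---|
| larch run | 0.84 | 0.084 |
| larch run | 2.6 | 0.283 |
| larch run | 4.9 | 0.444 |
| larch run | 7.8 | 0.563 |
| larch run | 11 | 0.602 |
| larch run | 15 | 0.641 |
| larch run | 19 | 0.667 |
| cedar run | 0.84 | 0.338 |
| cedar run | 2.6 | 0.737 |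
| cedar run | 4.9 | 0.791 |
| cedar run | 7.8 | 0.807 |
| cedar run | 11 | 0.813 |
| cedar run | 15 | 0.788 |
| cedar run | 19 | 0.791 |
| oak run | 0.84 | 0.333 |
| oak run | 2.6 | 0.830 |
| oak run | 4.9 | 0.928 |
| oak run | 7.8 | 0.938 |
| oak run | 11 | 0.936 |
| oak run | 15 | 0.929 |
| oak run | 19 | 0.896 |

(standard deviation of a reading: 0.01 M)

- Overall: starting material + reagent -> target, with free catalyst as catalyst.
- Constant volume, constant temperature.
- "The second partner" is reagent.
- An order is taken over about fifteen percent of the charge, up and down.

* how the opening rate goes with [reagent] round the charge of the larch run: the exponent of the rate at two percent of starting material gone to target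
* how the opening rate goes with [starting material] round the charge of the larch run: the exponent of the rate at two percent of starting material gone to target (one fixed amount of target, the same in the runs compared)
* target in the ash run at 48 min, as a share of the starting material charged

For the ash run you can solve two extreme flasks. If nothing leaks away, target ends at the reagent charge, 80.0% of the starting material. If nothing more happens after the last larch reading, target stays at 66.7%. To join them, look at the oak run, where reagent is in excess and the ceiling is the starting material charge. Its readings from 4.9 min to 15 min average 0.0673 M short of that ceiling. The cedar run, with starting material in excess, ends at 0.791 M against a reagent charge of 0.800 M, so I place the loss on the starting material side and take it as first order.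

Call the midpoint time the moment target reaches 0.500 M in a flask charged with 1.00 M of starting material. A curve falling from the charge to nothing holds about the charge times its midpoint time. Interpolated, oak's midpoint time is 1.43 min, so the leak, the share of the charge lost per minute of exposure, reads 0.0470 /min. The larch midpoint time reads 6.26 min, so the loss there comes to 0.294 M, more than the leftover. Target therefore ends at the charge minus the loss, 70.6% by my reckoning, below the first extreme and above the second.

The forecast gives orders of 1 in reagent and 1 in starting material, and 71% for the ash run, reading the larch run as one that “looks like target-driven acceleration”.

The flask gives orders of 1.0 and 1.0, with rate ratios of 3.1 for cedar and 3.1 for oak against larch, and 68.5% for the ash run.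

    2 free catalyst ⇌ catalyst dimer, settled at all times (122.0 /M)
    free catalyst + starting material + reagent → target + free catalyst (16.50 /M²/min)
    starting material + reagent + target → 2 target (0.7200 /M²/min)
    starting material → decomposed substrate (0.06120 /min)

The leak is the step to decomposed substrate. The step in which target makes more target raises the ash result from 49.7% to 68.5%. Counting the missing share as leak times exposure, the ash run misses 31.5% with that step and 50.3% without it, so at one leak, read above as 0.0470 /min, whose value cancels, the exposure without the step is 1.60 times the exposure with it.

The numbers in the tables are calculated from invented constants, and the scatter is random.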